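**Proposed synthesis of CNP0017937.0: 5-bromo-2-(3,5-dibromo-2-methoxyphenoxy)phenol (14)**

## The problem

Target 14 is a tribrominated diaryl ether in which two benzene rings are joined through a single oxygen atom: ring A carries the bridging oxygen at C1, a methoxy group at C2 and bromine at C3 and C5, and ring B carries the bridging oxygen at C1', a free hydroxyl at C2' and bromine at C4'. There is no stereocentre, so every control problem is one of regiochemistry and of telling the two ortho oxygen functions apart, one of which must end as a methyl ether and the other as a free phenol. The ring A bromines sit ortho and para to the methoxy group, whereas the ring B bromine sits para to the bridging oxygen and meta to the hydroxyl, which is not where a free phenol would direct an electrophile. The three aryl bromides exclude alkyllithium reagents, zerovalent transition metals and reductive conditions, and C4–H between the two ring A bromines is acidic enough to make lithium dialkylamide bases unsafe. The feature that opens the molecule is that C1' and C2' of ring B are adjacent and both oxygenated. The C1'–C2' bond can therefore be mapped onto a bond between C3 of a 3-acyloxy-2-pyrone and the oxygen-bearing carbon of an aryl ethynyl ether, with C2' to C5' coming from pyrone carbons C3 to C6, C6' and C1' from the alkyne, and carbon dioxide as the only by-product.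

## Retrosynthesis

**14 to 13 (O–acyl bond).** The free C2' hydroxyl is traced back to the acetate 13. The ester is the form in which this oxygen enters the molecule, so no separate protection step is needed. The forward reaction only has to be a mild methanolysis that leaves three aryl bromides and two ethers alone.

**13 to 12 (C4'–Br bond).** The ring B bromine is removed next. With the C2' oxygen masked as an acetate, the bridging oxygen is the strongest donor on ring B and C4' is para to it. A free phenol would direct to C5' and C3' instead, which is why the bromination precedes deacetylation. Carrying this bromine through the ring-forming step was considered, but a C5-brominated analogue of 10 is not readily available and its preparation would pose its own regiochemical question. The forward reaction must discriminate C4' from C6' and C5' and leave the deactivated ring A untouched.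

**12 to 8 + 10 (C1'–C2' and C5'–C6' bonds, through 11).** Ring B is opened into the ynol ether 8 and the acetoxypyrone 10. This cut is preferred over a C–O disconnection of the diaryl ether because it produces the ortho dioxygenated ring with its two oxygens already differentiated, one as aryl ether and one as ester. It also forms the benzene at the correct oxidation level, since the bridged lactone 11 aromatises by decarboxylative cycloreversion. The precursors are much simpler: 10 is a one-step derivative of a commercial pyrone, and 8 contains only ring A and two carbons. The forward reaction must be regioselective (aryloxy carbon bonded to pyrone C3) and must outpace self-oligomerisation of 8.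

**10 to 9 (O–acyl bond).** The diene 10 is the acetate of commercial 3-hydroxy-2H-pyran-2-one 9.

**8 to 7 to 5 (triple bond from a vinyl ether, through 6).** The ethynyl ether 8 is traced to the bromovinyl ether 7 by dehydrobromination, and 7 to the vinyl ether 5 by addition of bromine across the double bond (dibromide 6) and loss of one equivalent of hydrogen bromide. The better-known entry to terminal ynol ethers through dichlorovinyl ethers requires alkyllithium reagents and is excluded by the aryl bromides. The route through 7 needs only an amidine and an alkoxide base, and 7 is a storable precursor from which labile 8 can be released immediately before use.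

**5 to 4 (O–vinyl bond).** The vinyl ether comes from phenol 4 by catalytic vinyl transfer from a vinyl ester. This is one step, against two for alkylation and elimination, and it uses no strong base.

**4 to 2 to 1 (C–O bond by oxidative aryl migration, through 3).** Phenol 4 cannot be made by brominating a guaiacol, because bromine would enter ortho and para to the hydroxyl. In commercial 3,5-dibromosalicylaldehyde 1 the bromines are already ortho and para to the oxygen that becomes the methoxy group. O-methylation gives 2, and peracid oxidation through formate 3 converts the formyl carbon into the phenol oxygen that later forms the bridge.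

## Roads not taken

**Alternative 1:** The cut runs through ring A at C1–C6 and C3–C4. The ring B ketone 1-(4-bromo-2-nitrophenoxy)propan-2-one A1 would add in Michael fashion to acrolein A2, and the methyl ketone would close by aldol condensation to racemic 6-(4-bromo-2-nitrophenoxy)cyclohex-2-en-1-one A3. Oxidative aromatisation of A3 under electrophilic bromination would be expected to give the phenol and brominate it ortho and para to the new hydroxyl in one operation, giving 2,4-dibromo-6-(4-bromo-2-nitrophenoxy)phenol A4. O-methylation of A4 and exchange of the nitro group for hydroxyl (reduction, diazotisation, hydrolysis) would complete 14.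
- Merits: the ring B bromine is in place from the start, and both ring A bromines are directed by a free phenol, so no bromine position depends on a subtle preference. At about six operations it is shorter than the chosen route.
- Weak points: A1 has two enolisable positions and a nitro-activated aryl ether that alkoxide or hydroxide can cleave by ipso substitution. A2 polymerises readily under base. The end game after A4 must reduce a nitro group beside three aryl bromides and then hydrolyse a diazonium salt on a hindered, polyhalogenated ring, a step that is seldom clean.
- Comparison: Alternative 1 is shorter and surer in bromine placement. The chosen plan sets against it a neutral, thermal ring formation, an end game of two mild steps, and a C2' oxygen that is present as an ester from the outset and not as a nitrogen placeholder.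

**Alternative 2:** No ring is made; the cut removes the three C–Br bonds from a preformed diaryl ether. 2,2'-Oxydiphenol A5 would be desymmetrised as its mono-sulfonate 2-(2-hydroxyphenoxy)phenyl methanesulfonate A6. A threefold electrophilic bromination of A6 would then place two bromines ortho and para to the free hydroxyl and the third para to the bridging oxygen on the sulfonate ring, giving 5-bromo-2-(3,5-dibromo-2-hydroxyphenoxy)phenyl methanesulfonate A7. Methylation of A7 and sulfonate cleavage would finish 14.
- Merits: it is the shortest plan (four operations from A5), uses only classical reactions and has no labile intermediate.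
- Weak points: the mono-sulfonylation of A5 to A6 is statistical. The third bromination must take place on a sulfonate-deactivated ring after the phenol ring has taken two bromines, and must stop there; under- and over-brominated congeners of A7 would be hard to separate.
- Comparison: in step economy and in the reliability of each individual reaction, Alternative 2 is better than the chosen plan. The chosen plan sets against it rings that are distinct from the first step, ring A bromines bought in place, a single bromine introduced by directed substitution, and a ring B assembly in which the two oxygens cannot be confused.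

**Alternative 3:** The cut runs through ring B at C1'–C6' and C3'–C4'. The ring A ketone 1-(3,5-dibromo-2-methoxyphenoxy)propan-2-one A8, which would come from phenol 4 by O-alkylation, would undergo Michael addition to ethyl acrylate A9 and Claisen cyclisation to racemic 4-(3,5-dibromo-2-methoxyphenoxy)cyclohexane-1,3-dione A10. The carbonyl destined to become C4' would then be exchanged for bromine, giving the vinylogous acid bromide racemic 3-bromo-6-(3,5-dibromo-2-methoxyphenoxy)cyclohex-2-en-1-one A11, and dehydrogenation of A11 would give 14.
- Merits: it shares 4 with the chosen route and uses cheap reagents. C4' is marked by a carbonyl group, so the bromine position does not rest on an aromatic substitution preference; in this respect it is better than the chosen plan.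
- Weak points: the deoxybromination must choose between the two carbonyls of A10. The bromoenone A11 is sensitive to hydrolysis and addition–elimination and would have to survive a dehydrogenation for which there is little guidance. The annulation base must also discriminate the two α-positions of A8, and a second Michael addition to A9 can compete with ring closure.
- Comparison: the chosen route needs no oxidation-level adjustment, since cycloaddition and cycloreversion give the benzene directly. Its late bromination occurs on an arene where one position is clearly favoured. It pays for this with the labile ynol ether 8.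

Key step: step 7

Remark: bromovinyl ether 7 is expected as a Z-rich mixture of double-bond isomers; it is named, drawn and listed as the Z isomer, and both isomers converge on 8.

## Route

Step 1
Reactants: 1 3,5-dibromo-2-hydroxybenzaldehyde (3,5-dibromosalicylaldehyde)
Product: 2 3,5-dibromo-2-methoxybenzaldehyde
Conditions: MeI, K2CO3, DMF, rt
Reagents that add atoms: iodomethane, CI
Why: Williamson ether synthesis; the phenol is acidified by two bromines and the formyl group, so K2CO3 suffices, and the aldehyde and aryl bromides are inert.

Step 2
Reactants: 2 3,5-dibromo-2-methoxybenzaldehyde
Product: 4 3,5-dibromo-2-methoxyphenol, via aryl formate 3 (not isolated)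
Conditions: mCPBA, CH2Cl2, rt; aq. Na2SO3/NaHCO3 wash; then K2CO3 (cat.), MeOH, rt
Reagents that add atoms: 3-chloroperoxybenzoic acid (mCPBA), O=C(OO)c1cccc(Cl)c1
Why: Baeyer–Villiger (Dakin-type) oxidation; the ortho methoxy group supports migration of the aryl group in the Criegee intermediate to give formate 3, which is cleaved by base-catalysed methanolysis without touching the bromides.

Step 3
Reactants: 4 3,5-dibromo-2-methoxyphenol
Product: 5 1,5-dibromo-3-(ethenyloxy)-2-methoxybenzene
Conditions: vinyl acetate (3 equiv), [Ir(cod)Cl]2 (2 mol %), Na2CO3 (0.6 equiv), PhMe, 100 °C
Reagents that add atoms: vinyl acetate, C=COC(C)=O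
Why: Iridium-catalysed transfer vinylation of a phenol (addition of the phenoxide to the coordinated vinyl ester, then β-acetoxy elimination); the aryl bromides do not react with the iridium catalyst under these conditions and no strong base is needed.

Step 4
Reactants: 5 1,5-dibromo-3-(ethenyloxy)-2-methoxybenzene
Product: 7 (Z)-1,5-dibromo-3-[(2-bromoethenyl)oxy]-2-methoxybenzene, via dibromoethyl ether 6 (not isolated)
Conditions: Br2 (1.05 equiv), CH2Cl2, −78 °C; then DBU (1.5 equiv), −78 °C to rt
Reagents that add atoms: bromine, BrBr
Why: Electrophilic addition of bromine to the enol ether is far faster than substitution on the deactivated ring A and gives racemic α-bromo ether 6, whose stereocentre is removed at once by E2 dehydrobromination with the amidine base; any E isomer or 1-bromovinyl regioisomer leads to the same alkyne in step 5.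

Step 5
Reactants: 7 (Z)-1,5-dibromo-3-[(2-bromoethenyl)oxy]-2-methoxybenzene
Product: 8 1,5-dibromo-3-(ethynyloxy)-2-methoxybenzene
Conditions: KOtBu (2.5 equiv), THF, −78 to 0 °C; cold aq. NH4Cl; kept as a dry PhMe solution and used at once
Reagents that add atoms: none
Why: Base-induced dehydrobromination of a β-bromo enol ether (anti E2 elimination in the Z isomer, where the hydrogen on the oxygen-bearing carbon is anti to bromine); a hindered alkoxide is used because alkyllithium or lithium dialkylamide bases would attack the aryl bromides or metalate C4–H between them.

Step 6
Reactants: 9 3-hydroxy-2H-pyran-2-one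
Product: 10 2-oxo-2H-pyran-3-yl acetate (3-acetoxy-2H-pyran-2-one)
Conditions: Ac2O, pyridine, CH2Cl2, 0 °C to rt
Reagents that add atoms: acetic anhydride, CC(=O)OC(C)=O
Why: O-acylation of the enolic hydroxyl; the acetate removes the acidic proton that would hydrate the ynol ether and becomes the protecting group of the future C2' phenol.

Step 7
Reactants: 8 1,5-dibromo-3-(ethynyloxy)-2-methoxybenzene; 10 2-oxo-2H-pyran-3-yl acetate
Product: 12 2-(3,5-dibromo-2-methoxyphenoxy)phenyl acetate, via bicyclic lactone 11 (not isolated)
Conditions: 10 (3 equiv), BHT (cat.), dry o-xylene, 130 °C, 8 added by syringe pump as a PhMe solution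
Reagents that add atoms: none
Why: This is a Diels–Alder/retro-Diels–Alder benzannulation, and the closest known reaction type is the cycloaddition of 2-pyrones with alkynes (including heteroatom-substituted alkynes), which gives benzenes after loss of CO2. The C3–C6 diene of 10 and the triple bond of 8 should combine in a thermally allowed, asynchronous (4+2) cycloaddition in which the terminal alkyne carbon, the nucleophilic β-carbon of the ynol ether, bonds first to C6 of the pyrone, the position of conjugate attack. The developing charges are then an oxocarbenium-like carbon beside the aryloxy oxygen and a lactone dienolate centred on C3, and their union forms the C1'–C2' bond and places the aryloxy carbon next to the acetoxy carbon. Ring B is thus closed by an intermolecular (4+2) cycloaddition as the bridged bicyclic lactone 11, whose lactone bridge is expelled as CO2 in a cycloreversion driven by aromatisation, so the benzene appears directly at the right oxidation level. No stereocentre survives, because the two bridgehead centres of racemic 11 are erased on aromatisation. The only selectivity required is regiochemical, and it is secured by the matched polarisation of the two partners, the same orientation that enol ethers and ketene acetals show toward 3-substituted 2-pyrones. Self-oligomerisation of 8 is suppressed by keeping its stationary concentration low (slow addition to excess 10) and by a radical inhibitor, while the aryl bromides, methyl ether and acetate are inert under neutral thermal conditions.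

Step 8
Reactants: 12 2-(3,5-dibromo-2-methoxyphenoxy)phenyl acetate
Product: 13 5-bromo-2-(3,5-dibromo-2-methoxyphenoxy)phenyl acetate
Conditions: Br2 (1.05 equiv), NaOAc, AcOH, rt
Reagents that add atoms: bromine, BrBr
Why: Electrophilic aromatic bromination; on ring B the diaryl ether oxygen is the strongest donor and the acetoxy group a weak one, so substitution is expected para to the bridging oxygen at C4' (C6' is hindered), while ring A is deactivated by two bromines, every position ortho or para to its methoxy group is blocked and its remaining C4–H and C6–H are flanked by bromine or by the ether; NaOAc buffers the HBr so the acetate stays in place.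

Step 9
Reactants: 13 5-bromo-2-(3,5-dibromo-2-methoxyphenoxy)phenyl acetate
Product: 14 5-bromo-2-(3,5-dibromo-2-methoxyphenoxy)phenol (CNP0017937.0)
Conditions: K2CO3 (0.2 equiv), MeOH, rt; then dilute HCl
Reagents that add atoms: none
Why: Base-catalysed transesterification (methanolysis) of an aryl acetate; the aryl bromides, methyl ether and diaryl ether are untouched.

## Compound list

1 | 3,5-dibromo-2-hydroxybenzaldehyde (3,5-dibromosalicylaldehyde) | O=Cc1cc(Br)cc(Br)c1O | starting material
2 | 3,5-dibromo-2-methoxybenzaldehyde | COc1c(Br)cc(Br)cc1C=O | intermediate
3 | 3,5-dibromo-2-methoxyphenyl formate | COc1c(Br)cc(Br)cc1OC=O | intermediate (not isolated)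
4 | 3,5-dibromo-2-methoxyphenol | COc1c(Br)cc(Br)cc1O | intermediate
5 | 1,5-dibromo-3-(ethenyloxy)-2-methoxybenzene | COc1c(Br)cc(Br)cc1OC=C | intermediate
6 | racemic 1,5-dibromo-3-(1,2-dibromoethoxy)-2-methoxybenzene | COc1c(Br)cc(Br)cc1OC(Br)CBr | intermediate (not isolated)
7 | (Z)-1,5-dibromo-3-[(2-bromoethenyl)oxy]-2-methoxybenzene | COc1c(Br)cc(Br)cc1O/C=C\Br | intermediate
8 | 1,5-dibromo-3-(ethynyloxy)-2-methoxybenzene | COc1c(Br)cc(Br)cc1OC#C | intermediate
9 | 3-hydroxy-2H-pyran-2-one | Oc1cccoc1=O | starting material
10 | 2-oxo-2H-pyran-3-yl acetate (3-acetoxy-2H-pyran-2-one) | CC(=O)Oc1cccoc1=O | intermediate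
11 | racemic 5-(3,5-dibromo-2-methoxyphenoxy)-3-oxo-2-oxabicyclo[2.2.2]octa-5,7-dien-4-yl acetate | CC(=O)OC12C=CC(OC1=O)C=C2Oc1cc(Br)cc(Br)c1OC | intermediate (not isolated)
12 | 2-(3,5-dibromo-2-methoxyphenoxy)phenyl acetate | COc1c(Br)cc(Br)cc1Oc1ccccc1OC(C)=O | intermediate
13 | 5-bromo-2-(3,5-dibromo-2-methoxyphenoxy)phenyl acetate | COc1c(Br)cc(Br)cc1Oc1ccc(Br)cc1OC(C)=O | intermediate
14 | 5-bromo-2-(3,5-dibromo-2-methoxyphenoxy)phenol | COc1c(Br)cc(Br)cc1Oc1ccc(Br)cc1O | target

## Step count and risk

Total step count: 9. Longest linear sequence: 8 steps (steps 1–5 and 7–9); step 6 is a one-step branch that supplies the diene.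

**Step 7 (key step).** The most likely failure is that the cycloaddition is too slow to compete with thermal self-oligomerisation of the ynol ether, because the acetoxypyrone is only a moderately electron-poor diene for this inverse-demand pairing. Loss of regiocontrol is less likely. The fallback gives up the ring construction and forms the diaryl ether C–O bond by nucleophilic aromatic substitution. It sets out from phenol 4, which is heated with commercial 5-bromo-2-fluorobenzaldehyde and K2CO3 in DMF to give 5-bromo-2-(3,5-dibromo-2-methoxyphenoxy)benzaldehyde F1. Baeyer–Villiger oxidation of F1 with mCPBA then gives 5-bromo-2-(3,5-dibromo-2-methoxyphenoxy)phenyl formate F2, and methanolysis of F2 comes back to the route at target 14. The ring B bromine is bought in place, so steps 8 and 9 are not needed.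

**Step 5.** The terminal ynol ether may oligomerise or hydrate during work-up and concentration, the minor E isomer may eliminate slowly because it requires syn elimination, and alkoxide may add across the triple bond if the mixture is warmed. The fallback sets out from 7 and never handles a free terminal alkyne. Elimination with excess KN(SiMe3)2 (a silylamide far weaker than a dialkylamide, so that C4–H should be left alone) in THF at −78 °C, followed by chlorotrimethylsilane in the same flask, should give the more robust [(3,5-dibromo-2-methoxyphenoxy)ethynyl]trimethylsilane F3. Heating F3 with 10 should give, through racemic 5-(3,5-dibromo-2-methoxyphenoxy)-3-oxo-6-(trimethylsilyl)-2-oxabicyclo[2.2.2]octa-5,7-dien-4-yl acetate F4, the arene 2-(3,5-dibromo-2-methoxyphenoxy)-3-(trimethylsilyl)phenyl acetate F5. Protodesilylation of F5 with trifluoroacetic acid, ipso to silicon and activated by the ortho aryloxy group, comes back to the route at 12.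

**Step 2.** Hydride migration may compete with aryl migration in the Criegee intermediate and divert material to the benzoic acid, because the ring is electron-poor and the methoxy group, flanked by bromine and the formyl group, is twisted out of conjugation. The fallback sets out from 2 and replaces the migrating hydrogen by a methyl group, a poor migrator. Addition of MeMgBr gives racemic 1-(3,5-dibromo-2-methoxyphenyl)ethan-1-ol F6, oxidation with MnO2 gives 1-(3,5-dibromo-2-methoxyphenyl)ethan-1-one F7, and Baeyer–Villiger oxidation (mCPBA, catalytic trifluoroacetic acid) gives 3,5-dibromo-2-methoxyphenyl acetate F8. Methanolysis of F8 comes back to the route at 4.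

**Step 8.** Regiocontrol would erode if the acetate were partly cleaved under the acidic conditions, because a free phenol directs bromine para and ortho to the hydroxyl; over-bromination is the second concern. The fallback sets out from 12 and exchanges the ester for an acid-stable, more deactivating sulfonate. Methanolysis gives 2-(3,5-dibromo-2-methoxyphenoxy)phenol F9, methanesulfonyl chloride and Et3N give 2-(3,5-dibromo-2-methoxyphenoxy)phenyl methanesulfonate F10, and bromination in buffered acetic acid gives 5-bromo-2-(3,5-dibromo-2-methoxyphenoxy)phenyl methanesulfonate F11. Cleavage of the sulfonate of F11 with KOH in aqueous methanol at reflux comes back to the route at 14.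

**Step 3.** Catalyst turnover may be slow, because the phenoxide of an acidic, ortho-substituted phenol adds poorly to the coordinated vinyl ester and the vinyl transfer is reversible. The fallback sets out from 4 and builds the vinyl group by alkylation and elimination: excess 1,2-dibromoethane with K2CO3 in refluxing MeCN gives 1,5-dibromo-3-(2-bromoethoxy)-2-methoxybenzene F12, and E2 elimination of F12 with KOtBu in THF at 0 °C comes back to the route at 5.

## Further compounds

F1 | step 7 | 5-bromo-2-(3,5-dibromo-2-methoxyphenoxy)benzaldehyde | COc1c(Br)cc(Br)cc1Oc1ccc(Br)cc1C=O
F2 | step 7 | 5-bromo-2-(3,5-dibromo-2-methoxyphenoxy)phenyl formate | COc1c(Br)cc(Br)cc1Oc1ccc(Br)cc1OC=O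
F3 | step 5 | [(3,5-dibromo-2-methoxyphenoxy)ethynyl]trimethylsilane | COc1c(Br)cc(Br)cc1OC#C[Si](C)(C)C
F4 | step 5 | racemic 5-(3,5-dibromo-2-methoxyphenoxy)-3-oxo-6-(trimethylsilyl)-2-oxabicyclo[2.2.2]octa-5,7-dien-4-yl acetate | CC(=O)OC12C=CC(OC1=O)C([Si](C)(C)C)=C2Oc1cc(Br)cc(Br)c1OC
F5 | step 5 | 2-(3,5-dibromo-2-methoxyphenoxy)-3-(trimethylsilyl)phenyl acetate | COc1c(Br)cc(Br)cc1Oc1c(OC(C)=O)cccc1[Si](C)(C)C
F6 | step 2 | racemic 1-(3,5-dibromo-2-methoxyphenyl)ethan-1-ol | COc1c(Br)cc(Br)cc1C(C)O
F7 | step 2 | 1-(3,5-dibromo-2-methoxyphenyl)ethan-1-one | COc1c(Br)cc(Br)cc1C(C)=O
F8 | step 2 | 3,5-dibromo-2-methoxyphenyl acetate | COc1c(Br)cc(Br)cc1OC(C)=O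
F9 | step 8 | 2-(3,5-dibromo-2-methoxyphenoxy)phenol | COc1c(Br)cc(Br)cc1Oc1ccccc1O
F10 | step 8 | 2-(3,5-dibromo-2-methoxyphenoxy)phenyl methanesulfonate | COc1c(Br)cc(Br)cc1Oc1ccccc1OS(C)(=O)=O
F11 | step 8 | 5-bromo-2-(3,5-dibromo-2-methoxyphenoxy)phenyl methanesulfonate | COc1c(Br)cc(Br)cc1Oc1ccc(Br)cc1OS(C)(=O)=O
F12 | step 3 | 1,5-dibromo-3-(2-bromoethoxy)-2-methoxybenzene | COc1c(Br)cc(Br)cc1OCCBr
A1 | alternative 1 | 1-(4-bromo-2-nitrophenoxy)propan-2-one | CC(=O)COc1ccc(Br)cc1[N+](=O)[O-]
A2 | alternative 1 | acrolein | C=CC=O
A3 | alternative 1 | racemic 6-(4-bromo-2-nitrophenoxy)cyclohex-2-en-1-one | O=C1C=CCCC1Oc1ccc(Br)cc1[N+](=O)[O-]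
A4 | alternative 1 | 2,4-dibromo-6-(4-bromo-2-nitrophenoxy)phenol | Oc1c(Br)cc(Br)cc1Oc1ccc(Br)cc1[N+](=O)[O-]
A5 | alternative 2 | 2,2'-oxydiphenol | Oc1ccccc1Oc1ccccc1O
A6 | alternative 2 | 2-(2-hydroxyphenoxy)phenyl methanesulfonate | CS(=O)(=O)Oc1ccccc1Oc1ccccc1O
A7 | alternative 2 | 5-bromo-2-(3,5-dibromo-2-hydroxyphenoxy)phenyl methanesulfonate | CS(=O)(=O)Oc1cc(Br)ccc1Oc1cc(Br)cc(Br)c1O
A8 | alternative 3 | 1-(3,5-dibromo-2-methoxyphenoxy)propan-2-one | CC(=O)COc1cc(Br)cc(Br)c1OC
A9 | alternative 3 | ethyl acrylate | C=CC(=O)OCC
A10 | alternative 3 | racemic 4-(3,5-dibromo-2-methoxyphenoxy)cyclohexane-1,3-dione | COc1c(Br)cc(Br)cc1OC1CCC(=O)CC1=O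
A11 | alternative 3 | racemic 3-bromo-6-(3,5-dibromo-2-methoxyphenoxy)cyclohex-2-en-1-one | COc1c(Br)cc(Br)cc1OC1CCC(Br)=CC1=O
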